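**Plan**

- Retrosynthesis: the five benzyl ethers are removed last. Before that, the O1–C2 and O1''–C2'' bonds are cut together with the C2=C3 and C2''=C3'' unsaturations, then the two enone Cα=Cβ bonds (aldol), then the C3'–C8'' biaryl bond (cross-coupling).
- Enabling feature: ring C (O1, C2, C3, C4) and ring F (O1'', C2'', C3'', C4'') are both 2-aryl-4-pyranones whose ring oxygen sits ortho to the acyl carbon on benzo rings A and D. Each is therefore the retron of a 2'-hydroxychalcone, and the skeleton opens to one bichalcone carried by the ring B–ring D biaryl.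
- Forward order: the ring D acetophenone is iodinated at C3' and coupled to a ring B boronate, so the biaryl is made first. The enone towards ring E is built next, then the enone towards ring A. Rings C and F close last, in one operation.
- Stereochemistry: the target has no stereocentre. The only stereo-elements on the way are the two E enones (thermodynamic, from aldol condensation), and both vanish on ring closure. The C8'' attachment is a regiochemical matter, fixed by which ring D oxygen is left free.

Key step: step 11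

Remark: the C3'–C8'' axis is treated as configurationally unresolved (the target is specified without axial chirality), so no control of the axis is attempted.

**Route**

Step 1
Reactants: 1 2',4',6'-trihydroxyacetophenone
Product: 2 1-[2,4-bis(benzyloxy)-6-hydroxyphenyl]ethanone
Conditions: BnBr (2.1 equiv), K2CO3, DMF, rt
Reagents that add atoms: benzyl bromide, BrCc1ccccc1
Why: Williamson ether synthesis, in which the 4'-hydroxyl and one ortho hydroxyl are alkylated while the remaining ortho hydroxyl is held in a hydrogen bond to the acetyl oxygen and should stay free under these mild conditions.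

Step 2
Reactants: 2 1-[2,4-bis(benzyloxy)-6-hydroxyphenyl]ethanone
Product: 3 1-[4,6-bis(benzyloxy)-2-hydroxy-3-iodophenyl]ethanone
Conditions: NIS (1.0 equiv), CF3CO2H (cat.), MeCN, 0 °C to rt
Reagents that add atoms: N-iodosuccinimide, O=C1CCC(=O)N1I
Why: Electrophilic aromatic iodination, expected at C3' (ortho to the free phenol, para to the 6'-benzyloxy group) as is established for 2'-hydroxy-4',6'-dialkoxyacetophenones, with one equivalent of reagent at low temperature to limit di-iodination.

Step 3
Reactants: 4 3-bromo-4-hydroxybenzaldehyde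
Product: 5 4-(benzyloxy)-3-bromobenzaldehyde
Conditions: BnBr (1.1 equiv), K2CO3, DMF, rt
Reagents that add atoms: benzyl bromide, BrCc1ccccc1
Why: Williamson ether synthesis on an acidic para-formyl phenol, which should proceed cleanly and leave aldehyde and bromide untouched.

Step 4
Reactants: 5 4-(benzyloxy)-3-bromobenzaldehyde
Product: 6 2-[4-(benzyloxy)-3-bromophenyl]-1,3-dioxolane
Conditions: HOCH2CH2OH, TsOH·H2O (cat.), toluene, reflux, Dean–Stark
Reagents that add atoms: ethylene glycol, OCCO
Why: Acid-catalysed acetalisation with azeotropic removal of water masks the aldehyde as a base-stable 1,3-dioxolane, so that it cannot compete in the first aldol condensation.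

Step 5
Reactants: 6 2-[4-(benzyloxy)-3-bromophenyl]-1,3-dioxolane
Product: 7 2-[2-(benzyloxy)-5-(1,3-dioxolan-2-yl)phenyl]-4,4,5,5-tetramethyl-1,3,2-dioxaborolane
Conditions: B2pin2, PdCl2(dppf) (cat.), KOAc, 1,4-dioxane, 90 °C
Reagents that add atoms: bis(pinacolato)diboron, CC1(C)OB(OC1(C)C)B1OC(C)(C)C(C)(C)O1
Why: Miyaura borylation of an aryl bromide under weakly basic acetate conditions, which the acetal and the benzyl ether tolerate.

Step 6
Reactants: 3 1-[4,6-bis(benzyloxy)-2-hydroxy-3-iodophenyl]ethanone; 7 2-[2-(benzyloxy)-5-(1,3-dioxolan-2-yl)phenyl]-4,4,5,5-tetramethyl-1,3,2-dioxaborolane (1.3 equiv)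
Product: 8 1-[4,6-bis(benzyloxy)-3-[2-(benzyloxy)-5-(1,3-dioxolan-2-yl)phenyl]-2-hydroxyphenyl]ethanone
Conditions: Pd(OAc)2 (cat.), SPhos, K3PO4, toluene/H2O, 90 °C
Reagents that add atoms: none
Why: Suzuki–Miyaura coupling, in which the bulky electron-rich biarylphosphine SPhos is suited to the tri-ortho-substituted biaryl, the ortho phenol is carried as its phenoxide, and the acetal and methyl ketone are stable to aqueous phosphate.

Step 7
Reactants: 8 1-[4,6-bis(benzyloxy)-3-[2-(benzyloxy)-5-(1,3-dioxolan-2-yl)phenyl]-2-hydroxyphenyl]ethanone; 9 4-(benzyloxy)benzaldehyde (1.2 equiv)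
Product: 10 (E)-1-[4,6-bis(benzyloxy)-3-[2-(benzyloxy)-5-(1,3-dioxolan-2-yl)phenyl]-2-hydroxyphenyl]-3-[4-(benzyloxy)phenyl]prop-2-en-1-one
Conditions: KOH (aq. 50%), EtOH/THF, rt
Reagents that add atoms: none
Why: Claisen–Schmidt condensation of the only enolisable ketone with a non-enolisable aldehyde, the E enone arising from E1cB dehydration under thermodynamic control while the dioxolane is inert to hydroxide.

Step 8
Reactants: 10 (E)-1-[4,6-bis(benzyloxy)-3-[2-(benzyloxy)-5-(1,3-dioxolan-2-yl)phenyl]-2-hydroxyphenyl]-3-[4-(benzyloxy)phenyl]prop-2-en-1-one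
Product: 11 4-(benzyloxy)-3-[4,6-bis(benzyloxy)-2-hydroxy-3-[(E)-3-[4-(benzyloxy)phenyl]prop-2-enoyl]phenyl]benzaldehyde
Conditions: 1 M HCl (aq.), THF, rt
Reagents that add atoms: water, O
Why: Acid-catalysed acetal hydrolysis, fast for the dioxolane of an electron-rich benzaldehyde, so that brief exposure to dilute acid at room temperature should leave the 2'-hydroxychalcone and the benzyl ethers unchanged.

Step 9
Reactants: 12 2',6'-dihydroxy-4'-methoxyacetophenone
Product: 13 1-[2-(benzyloxy)-6-hydroxy-4-methoxyphenyl]ethanone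
Conditions: BnBr (1.05 equiv), K2CO3, acetone, reflux
Reagents that add atoms: benzyl bromide, BrCc1ccccc1
Why: Williamson mono-alkylation of a symmetrical 2,6-dihydroxyaryl ketone, which stops after one benzylation because the remaining hydroxyl becomes strongly hydrogen-bonded to the carbonyl.

Step 10
Reactants: 11 4-(benzyloxy)-3-[4,6-bis(benzyloxy)-2-hydroxy-3-[(E)-3-[4-(benzyloxy)phenyl]prop-2-enoyl]phenyl]benzaldehyde; 13 1-[2-(benzyloxy)-6-hydroxy-4-methoxyphenyl]ethanone (1.1 equiv)
Product: 14 (E)-1-[2-(benzyloxy)-6-hydroxy-4-methoxyphenyl]-3-[4-(benzyloxy)-3-[4,6-bis(benzyloxy)-2-hydroxy-3-[(E)-3-[4-(benzyloxy)phenyl]prop-2-enoyl]phenyl]phenyl]prop-2-en-1-one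
Conditions: KOH (aq. 50%), EtOH/THF, rt
Reagents that add atoms: none
Why: Claisen–Schmidt condensation in which 13 is the only enolisable partner and the aldehyde of 11 the most reactive electrophile, the enone already present being deactivated as its 2'-phenoxide and by its electron-rich β-aryl group.

Step 11
Reactants: 14 (E)-1-[2-(benzyloxy)-6-hydroxy-4-methoxyphenyl]-3-[4-(benzyloxy)-3-[4,6-bis(benzyloxy)-2-hydroxy-3-[(E)-3-[4-(benzyloxy)phenyl]prop-2-enoyl]phenyl]phenyl]prop-2-en-1-one
Product: 16 5,4',5'',7'',4'''-penta-O-benzylsequoiaflavone, via bis-flavanone 15 (not isolated)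
Conditions: I2 (0.2 equiv), DMSO, 130 °C
Reagents that add atoms: none
Why: Each 2'-hydroxychalcone unit closes by conjugate addition of its free phenol oxygen to the enone β-carbon, forming O1–C2 (ring C) and O1''–C2'' (ring F) at the flavanone level (15); iodine then iodinates the C3 and C3'' enols, loss of HI installs the C2=C3 and C2''=C3'' double bonds, and DMSO oxidises HI back to I2 so that a catalytic amount of iodine suffices. The closest known reaction is the iodine–DMSO oxidative cyclisation of 2'-hydroxychalcones to flavones, which mirrors in the flask what chalcone isomerase and flavone synthase do in the plant, here applied to two units of one molecule. Ring C and ring F each close in the 6-endo-trig mode (oxa-Michael addition). No stereocentre remains in 16, since the C2 and C2'' centres of 15 form without control and are erased by the dehydrogenation. The step needs ring F to close onto the ring D oxygen lying between the acyl carbon and the biaryl carbon, which is secured because that oxygen is the only free phenol of ring D (O5'' and O7'' are benzyl ethers), so ring B ends at C8''; in ring A the single free ortho phenol likewise allows only the 5-benzyloxy-7-methoxy pattern. Catalytic iodine keeps the HI concentration low, which should spare the benzyl ethers and the electron-rich C6, C8 and C6'' positions.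

Step 12
Reactants: 16 5,4',5'',7'',4'''-penta-O-benzylsequoiaflavone
Product: 17 sequoiaflavone
Conditions: BCl3 (1 M in CH2Cl2, excess), C6HMe5 (excess), CH2Cl2, –78 °C; then MeOH
Reagents that add atoms: none
Why: Lewis-acid debenzylation with a non-Lewis-basic cation scavenger, in which BCl3 cleaves the five aryl benzyl ethers at low temperature, pentamethylbenzene traps the benzyl cations by Friedel–Crafts alkylation before they can attack the phloroglucinol rings, and the unchelated 7-methyl ether should survive.

**Compound list**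

1 | 2',4',6'-trihydroxyacetophenone | CC(=O)c1c(O)cc(O)cc1O | starting material
2 | 1-[2,4-bis(benzyloxy)-6-hydroxyphenyl]ethanone | CC(=O)c1c(O)cc(OCc2ccccc2)cc1OCc1ccccc1 | intermediate
3 | 1-[4,6-bis(benzyloxy)-2-hydroxy-3-iodophenyl]ethanone | CC(=O)c1c(O)c(I)c(OCc2ccccc2)cc1OCc1ccccc1 | intermediate
4 | 3-bromo-4-hydroxybenzaldehyde | O=Cc1ccc(O)c(Br)c1 | starting material
5 | 4-(benzyloxy)-3-bromobenzaldehyde | O=Cc1ccc(OCc2ccccc2)c(Br)c1 | intermediate
6 | 2-[4-(benzyloxy)-3-bromophenyl]-1,3-dioxolane | Brc1cc(C2OCCO2)ccc1OCc1ccccc1 | intermediate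
7 | 2-[2-(benzyloxy)-5-(1,3-dioxolan-2-yl)phenyl]-4,4,5,5-tetramethyl-1,3,2-dioxaborolane | CC1(C)OB(c2cc(C3OCCO3)ccc2OCc2ccccc2)OC1(C)C | intermediate
8 | 1-[4,6-bis(benzyloxy)-3-[2-(benzyloxy)-5-(1,3-dioxolan-2-yl)phenyl]-2-hydroxyphenyl]ethanone | CC(=O)c1c(O)c(-c2cc(C3OCCO3)ccc2OCc2ccccc2)c(OCc2ccccc2)cc1OCc1ccccc1 | intermediate
9 | 4-(benzyloxy)benzaldehyde | O=Cc1ccc(OCc2ccccc2)cc1 | starting material
10 | (E)-1-[4,6-bis(benzyloxy)-3-[2-(benzyloxy)-5-(1,3-dioxolan-2-yl)phenyl]-2-hydroxyphenyl]-3-[4-(benzyloxy)phenyl]prop-2-en-1-one | O=C(/C=C/c1ccc(OCc2ccccc2)cc1)c1c(O)c(-c2cc(C3OCCO3)ccc2OCc2ccccc2)c(OCc2ccccc2)cc1OCc1ccccc1 | intermediate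
11 | 4-(benzyloxy)-3-[4,6-bis(benzyloxy)-2-hydroxy-3-[(E)-3-[4-(benzyloxy)phenyl]prop-2-enoyl]phenyl]benzaldehyde | O=Cc1ccc(OCc2ccccc2)c(-c2c(O)c(C(=O)/C=C/c3ccc(OCc4ccccc4)cc3)c(OCc3ccccc3)cc2OCc2ccccc2)c1 | intermediate
12 | 2',6'-dihydroxy-4'-methoxyacetophenone | COc1cc(O)c(C(C)=O)c(O)c1 | starting material
13 | 1-[2-(benzyloxy)-6-hydroxy-4-methoxyphenyl]ethanone | COc1cc(O)c(C(C)=O)c(OCc2ccccc2)c1 | intermediate
14 | (E,E)-bichalcone: (E)-1-[2-(benzyloxy)-6-hydroxy-4-methoxyphenyl]-3-[4-(benzyloxy)-3-[4,6-bis(benzyloxy)-2-hydroxy-3-[(E)-3-[4-(benzyloxy)phenyl]prop-2-enoyl]phenyl]phenyl]prop-2-en-1-one | COc1cc(O)c(C(=O)/C=C/c2ccc(OCc3ccccc3)c(-c3c(O)c(C(=O)/C=C/c4ccc(OCc5ccccc5)cc4)c(OCc4ccccc4)cc3OCc3ccccc3)c2)c(OCc2ccccc2)c1 | intermediate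
15 | bis-flavanone: 5-(benzyloxy)-2-[4-(benzyloxy)-3-[5,7-bis(benzyloxy)-2-[4-(benzyloxy)phenyl]-4-oxochroman-8-yl]phenyl]-7-methoxychroman-4-one, mixture of stereoisomers at C2 and C2'' | COc1cc(OCc2ccccc2)c2C(=O)CC(c3ccc(OCc4ccccc4)c(-c4c(OCc5ccccc5)cc(OCc5ccccc5)c5C(=O)CC(c6ccc(OCc7ccccc7)cc6)Oc45)c3)Oc2c1 | intermediate
16 | 5,4',5'',7'',4'''-penta-O-benzylsequoiaflavone: 5-(benzyloxy)-2-[4-(benzyloxy)-3-[5,7-bis(benzyloxy)-2-[4-(benzyloxy)phenyl]-4-oxo-4H-chromen-8-yl]phenyl]-7-methoxy-4H-chromen-4-one | COc1cc(OCc2ccccc2)c2c(=O)cc(-c3ccc(OCc4ccccc4)c(-c4c(OCc5ccccc5)cc(OCc5ccccc5)c5c(=O)cc(-c6ccc(OCc7ccccc7)cc6)oc45)c3)oc2c1 | intermediate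
17 | sequoiaflavone (7-O-methylamentoflavone) | COc1cc(O)c2c(=O)cc(-c3ccc(O)c(-c4c(O)cc(O)c5c(=O)cc(-c6ccc(O)cc6)oc45)c3)oc2c1 | target

**Totals and risks**

Total step count: 12.
Longest linear sequence: 9 steps (steps 3, 4, 5, 6, 7, 8, 10, 11, 12, from 3-bromo-4-hydroxybenzaldehyde).

Steps most likely to fail:

1. Step 6 (hindered biaryl coupling). Protodeboronation of the electron-rich ortho-alkoxy boronate and reductive deiodination of the iodophenol may outrun transmetalation and reductive elimination at the tri-ortho-substituted centre. The fallback sets out from 6 and returns at 8. Bromide 6 undergoes bromine–lithium exchange (n-BuLi, THF, –78 °C) and is quenched with Bu3SnCl to give tributyl[2-(benzyloxy)-5-(1,3-dioxolan-2-yl)phenyl]stannane F1. F1 is joined to iodide 3 in a copper-assisted Stille coupling (Pd(PPh3)4, CuI, CsF, DMF, 70 °C), which needs no aqueous base and has no protodeboronation pathway, to deliver biaryl 8.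

2. Step 10 (second aldol condensation beside an existing enone). Under hydroxide the enolate of 13 may add in conjugate fashion to the enone already in 11, or that enone may isomerise to its flavanone or suffer retro-aldol cleavage, before condensation at the aldehyde is complete. The fallback sets out from 13 and 11 and returns at 14. Ketone 13 is converted at –78 °C into its lithium phenoxide–enolate with LiN(SiMe3)2 (2.2 equiv, THF). It is then combined with aldehyde 11, pre-treated with one equivalent of the same base, in a kinetically controlled directed aldol addition that gives the β-hydroxy ketone 3-[4-(benzyloxy)-3-[4,6-bis(benzyloxy)-2-hydroxy-3-[(E)-3-[4-(benzyloxy)phenyl]prop-2-enoyl]phenyl]phenyl]-1-[2-(benzyloxy)-6-hydroxy-4-methoxyphenyl]-3-hydroxypropan-1-one F2 (racemic). F2 is dehydrated in a separate operation (TsOH cat., CH2Cl2, rt) through its stabilised benzylic cation to the E enone of 14.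

3. Step 11 (double oxidative cyclisation). The two halves may react at different rates, so that mixed flavanone/flavone material accumulates on prolonged heating. Meanwhile HI held in hot DMSO may strip the peri benzyl ethers at O5 and O5'' or iodinate C6, C8 or C6''. Loss of a benzyl group would still converge on 17 in step 12; ring iodination would not. The fallback sets out from 14 and returns at 16, and separates ring closure from dehydrogenation. Compound 14 is isomerised with NaOAc in refluxing EtOH to the bis-flavanone 15, which is isolated this time. It is then dehydrogenated with DDQ in refluxing 1,4-dioxane to 16, forming the same O1–C2 and O1''–C2'' bonds with no iodine species present.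

**Further compounds**

F1 | step 6 | tributyl[2-(benzyloxy)-5-(1,3-dioxolan-2-yl)phenyl]stannane | CCCC[Sn](CCCC)(CCCC)c1cc(C2OCCO2)ccc1OCc1ccccc1
F2 | step 10 | 3-[4-(benzyloxy)-3-[4,6-bis(benzyloxy)-2-hydroxy-3-[(E)-3-[4-(benzyloxy)phenyl]prop-2-enoyl]phenyl]phenyl]-1-[2-(benzyloxy)-6-hydroxy-4-methoxyphenyl]-3-hydroxypropan-1-one (racemic) | COc1cc(O)c(C(=O)CC(O)c2ccc(OCc3ccccc3)c(-c3c(O)c(C(=O)/C=C/c4ccc(OCc5ccccc5)cc4)c(OCc4ccccc4)cc3OCc3ccccc3)c2)c(OCc2ccccc2)c1
F0 | step 11 | none | none
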